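The left-handed product is the easiest thing to count in this flask, and the bench rule built on it says that each share of it took the same share of left-handed substrate while the right-handed substrate stood by, so that the gap between the two substrates, as a fraction of both charged together, equals the product.

| flask | left-handed substrate | right-handed substrate | gas | free catalyst | racemization catalyst | added ligand | remark | time |
|---|---|---|---|---|---|---|---|---|
| beta | 0.050 M | 0.050 M | 1.9 mM (held) | 1.2 mM | 0.84 mM | 2.5 mM | run made earlier |  |
| delta | 0.050 M | 0.050 M | 1.9 mM (held) | 1.2 mM | 1.3 mM | 2.5 mM | run made earlier |  |
| flask | 0.050 M | 0.050 M | 1.9 mM (held) | 1.2 mM | 0.60 mM | 2.5 mM |  | 50 min |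

- beta (time / min: left-handed substrate / %, right-handed substrate / %, left-handed product / %): 10.0: 48.4, 49.7, 1.3; 20.0: 44.6, 49.1, 5.6; 30.0: 45.9, 50.1, 7.5; 40.0: 43.4, 49.1, 8.1; 50.0: 41.3, 48.3, 10.3; 60.0: 39.2, 49.0, 10.9
- delta (time / min: left-handed substrate / %, right-handed substrate / %, left-handed product / %): 5.00: 47.9, 50.2, 1.1; 8.00: 48.4, 48.7, 3.0; 12.0: 47.5, 50.4, 3.2; 20.0: 47.0, 51.1, 5.2; 40.0: 43.4, 49.7, 8.7; 60.0: 41.7, 46.4, 10.9

(each reading ± 1 percentage point)

- part of the left-handed substrate and right-handed substrate charged together that has reacted at 50 min
- excess of left-handed product over right-handed product in the product at 50 min
- excess of right-handed substrate over left-handed substrate among what is left of the two at 50 min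

- free catalyst is single-handed; left-handed substrate and right-handed substrate are mirror images of each other, charged as a racemate, each of them at the stated concentration
- the numbers in the tables scatter with a standard deviation of 1 percentage point
- at the start none of the gas is in solution
- an excess is the difference of the two amounts in percent of their sum
- an excess is below zero if the other one leads

The product readings of the beta and delta runs agreed within the scatter at 40.0 min and 60.0 min, although the delta run held 1.55 times the racemization catalyst of the beta run, so I pooled the beta readings from 40.0 min on with the delta readings from 40.0 min on, whose times average 50.0 min. They gave a left-handed product of 9.78 % and 9.70 % reacted, and the rule, applied honestly to the flask, then gave an excess of right-handed substrate of 10.8 %.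

The rule's border appeared when I divided the gap by the product, a ratio that takes the pace of the uptake out of the comparison but still depends on the time the racemization catalyst has had to work. Over the last two readings of each run this ratio read 0.792 in the beta run and 0.561 in the delta run, lower with more racemization catalyst, where the rule asks for one. I took the shortfall from one, divided by the racemization catalyst charged and by the time, as the leak 0.00562 /mM/min, the mean of both runs and a reading with their scatter. This is a kinetic resolution with racemization running beside it. For the flask the leak gave a ratio of 0.831, a gap of 8.13 % and an excess of right-handed substrate of 9.00 %, less than the rule's. The tables hold no right-handed product, so I reckoned no excess in the product.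

The forecast, saying “The product curves for beta and delta coincide”, gave 10.3 %, 92 % and 8.4 %, the last lower than my 9.00 %.

The flask gave 9.97 % reacted, an excess of left-handed product of 90.5 % and an excess of right-handed substrate of 8.89 %.

    reagent + free catalyst + left-handed substrate → free catalyst + left-handed product (k = 1300 /M²/s)
    reagent + free catalyst + right-handed substrate → free catalyst + right-handed product (k = 59.0 /M²/s)
    left-handed substrate + racemization catalyst ⇌ right-handed substrate + racemization catalyst, rate k3*[racemization catalyst]*[left-handed substrate] forward; the back reaction follows from the equilibrium constant (k = 0.130 /M/s)
    2 reagent → self-condensation product (k = 0.0120 /M/s)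
    racemization catalyst + added ligand ⇌ idle complex (K = 410 /M, k = 4.50 /M/s)
    gas ⇌ reagent, rate k6*(csat - [reagent]) (kL = 0.00180 /s)

At 50.0 min the flask held a gap of 8.00 % against 9.50 % of left-handed product, a ratio of 0.843 where the leak had given 0.831. The neighbouring flask held 3.6 × 10⁻⁴ M of racemization catalyst, 0.600 of this flask's charge, and there the leak gave 0.899. That neighbouring flask held a ratio of 0.885, with an excess of right-handed substrate of 9.33 %.

The earlier runs and the new flask were computed for an exercise; noise was put on by code.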